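The ring is numbered C1 (tertiary carbinol bearing CH2OBz), C2 (ketone), C3=C4, C5 (CHOH), C6 (CHOBz). The C1 and C5 hydroxyls are cis and flank C6. Tying them into a benzylidene acetal and raising C6 to a ketone reveals a 1,3-dioxan-5-one. Its two alpha carbons are nucleophiles matched to the two electrophilic carbons of an acryloyl unit. One enamine alpha,alpha'-annulation with acryloyl chloride forms C4–C5 and C2–C1. It closes the carbocycle as a 2,4-dioxabicyclo[3.3.1]nonanedione and sets both stereocentres from the acetal carbon alone. The precursor is a monocyclic, D-threitol-derived dioxanone enamine with no carbocycle at all.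

Key step: step 4

The target numbering above (C1–C6, C7 = exocyclic CH2) is used in all Why lines.

Step 1
Reactants: 1 D-threitol
Product: 2 2,4-O-benzylidene-D-threitol = (2S,4R,5R)-4-(hydroxymethyl)-2-phenyl-1,3-dioxan-5-ol (phenyl and CH2OH equatorial and cis; 5-OH axial)
Conditions: PhCH(OMe)2 (1.0 equiv), CSA (cat.), DMF, 50 °C, reduced pressure
Reagents that add atoms: benzaldehyde dimethyl acetal COC(OC)c1ccccc1
Why: Acid-catalysed transacetalisation under equilibrating conditions favours the six-membered 1,3-dioxane; because the tetrol is C2-symmetric both 1,3-modes give the same compound, and the new acetal stereocentre settles with phenyl equatorial and cis to the equatorial CH2OH group (thermodynamic control).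

Step 2
Reactants: 2 2,4-O-benzylidene-D-threitol
Product: 3 (2S,4R,5R)-4-{[(tert-butyldimethylsilyl)oxy]methyl}-2-phenyl-1,3-dioxan-5-ol
Conditions: TBSCl (1.05 equiv), imidazole, CH2Cl2, 0 °C
Reagents that add atoms: tert-butyldimethylsilyl chloride CC(C)(C)[Si](C)(C)Cl
Why: Sterically controlled silylation takes the primary hydroxyl well ahead of the axial secondary one, and a silyl ether is chosen over the final benzoate because it is a poor leaving group beta to the future ketone.

Step 3
Reactants: 3 silyl ether alcohol
Product: 4 (2S,4R)-4-{[(tert-butyldimethylsilyl)oxy]methyl}-2-phenyl-1,3-dioxan-5-one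
Conditions: Dess–Martin periodinane, CH2Cl2, 0 °C to rt
Reagents that add atoms: none
Why: Dess–Martin oxidation of the secondary alcohol is near neutral, so acetal and silyl ether survive, and the alpha stereocentre (future C1) stays in its thermodynamically preferred equatorial 2,4-cis arrangement.

Step 4
Reactants: 4 dioxanone; 5 acryloyl chloride
Product: 8 (1R,3S,5S)-5-{[(tert-butyldimethylsilyl)oxy]methyl}-3-phenyl-2,4-dioxabicyclo[3.3.1]nonane-6,9-dione, via pyrrolidine enamine 6 (not isolated), via bicyclic iminium chloride 7 (not isolated)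
Conditions: pyrrolidine (1.5 equiv), 4 Å MS, PhH, rt, then evaporation of volatiles; 5 (1.1 equiv), PhH, 80 °C; then H2O, rt
Reagents that add atoms: acryloyl chloride (5) C=CC(=O)Cl; water O
Why: N-Acylation of the less substituted enamine 6 by 5 gives an N-acryloyl enammonium ion whose chair-like [3,3] shift (3-aza-Cope) joins the acryloyl beta carbon C4 to C5 and releases a ketene–iminium pair; loss of the C1 proton regenerates an enamine on the other side, which attacks the ketene carbon C2 to build quaternary C1 and give iminium chloride 7, hydrolysed to 8. The closest known reaction type is the alpha,alpha'-annulation of six-membered cyclic ketone enamines with acryloyl chloride to bicyclo[3.3.1]nonane-2,9-diones, and alpha,alpha'-annulations of 1,3-dioxan-5-one enamines with other three-carbon bis-electrophiles are also known. The one new ring, the six-membered carbocycle, closes in a 6-(enolendo)-exo mode at the ketene (or derived acyl chloride) carbon, which is possible only when the side chain on C5 is axial on the dioxane. C5 and C1 are therefore set together: the three-carbon bridge must span two axial positions on one face, and the acetal carbon, the only stereocentre that survives planarisation of C1, selects the face that carries its own axial hydrogen and keeps phenyl equatorial and exo, so that C1–H is replaced by C1–C2 with retention (self-regeneration of a stereocentre), any endo-phenyl diastereomer being separable at this stage. The regiochemistry needed (C4 to the CH2-derived carbon, C2 to the substituted carbon) follows from the position of the enamine double bond, held away from the CH2OTBS-bearing carbon by A(1,3) strain, and from the fixed order of conjugate bond first, acylation second. The poor silyloxy leaving group suppresses beta-elimination from the C1 enamine, and in 8 both carbons next to the bridge ketone are bridgeheads, so Bredt strain protects C5 from epimerisation.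

Step 5
Reactants: 8 bicyclic dione
Product: 10 (1R,3S,5S)-5-{[(tert-butyldimethylsilyl)oxy]methyl}-3-phenyl-2,4-dioxabicyclo[3.3.1]non-7-ene-6,9-dione, via trimethylsilyl enol ether 9 (not isolated)
Conditions: TMSOTf, Et3N, CH2Cl2, 0 °C; then Pd(OAc)2 (1.1 equiv), MeCN, rt
Reagents that add atoms: none
Why: Saegusa–Ito oxidation: only C3 can be enolised (C1 is quaternary and both carbons next to the bridge ketone are bridgeheads), so soft enolisation gives a single silyl enol ether, whose enolate complex of divalent palladium undergoes beta-hydride elimination from C4 to install C3=C4.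

Step 6
Reactants: 10 bicyclic enedione
Product: 11 (1R,3S,5R,9S)-5-{[(tert-butyldimethylsilyl)oxy]methyl}-9-hydroxy-3-phenyl-2,4-dioxabicyclo[3.3.1]non-7-en-6-one
Conditions: NaBH4, MeOH/CH2Cl2 (1:1), −78 °C
Reagents that add atoms: none
Why: Chemoselective borohydride reduction: at low temperature the bridge ketone, activated by two alpha C–O bonds, should react well ahead of the conjugated C2 carbonyl, and hydride should arrive axially with respect to the dioxane ring, on the face that carries only oxygen lone pairs and lies away from the enone bridge filling both flanking axial positions, which places the new C6 hydroxyl trans to the C1 and C5 oxygens (9S).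

Step 7
Reactants: 11 silyl ether alcohol
Product: 12 (1R,3S,5R,9S)-9-hydroxy-5-(hydroxymethyl)-3-phenyl-2,4-dioxabicyclo[3.3.1]non-7-en-6-one
Conditions: HF·pyridine, THF, 0 °C to rt
Reagents that add atoms: none
Why: Fluoride-driven desilylation in a mildly acidic medium frees the primary C7 hydroxyl without the basic conditions that could trigger retro-aldol cleavage of the beta-hydroxy ketone, and the benzylidene acetal is stable to it.

Step 8
Reactants: 12 diol
Product: 13 [(1R,3S,5R,9S)-9-(benzoyloxy)-6-oxo-3-phenyl-2,4-dioxabicyclo[3.3.1]non-7-en-5-yl]methyl benzoate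
Conditions: BzCl (3 equiv), pyridine, DMAP (cat.), CH2Cl2, 0 °C to rt
Reagents that add atoms: benzoyl chloride O=C(Cl)c1ccccc1
Why: DMAP-catalysed acylation esterifies the only two free hydroxyls (C6 and C7), the regiochemistry being guaranteed because the C1 and C5 oxygens are still locked in the acetal.

Step 9
Reactants: 13 dibenzoate acetal
Product: 14 [(1R,5R,6S)-6-(benzoyloxy)-1,5-dihydroxy-2-oxocyclohex-3-en-1-yl]methyl benzoate (target)
Conditions: TFA/H2O (9:1), CH2Cl2, 0 °C to rt
Reagents that add atoms: none
Why: Acid-catalysed acetal hydrolysis breaks only the bonds at the benzylic carbon, so the C1–O and C5–O bonds and all three stereocentres are untouched, while benzoates and enone tolerate the acid and acyl migration is slow at low pH.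

Compound list
1 | D-threitol, (2R,3R)-butane-1,2,3,4-tetrol | OC[C@@H](O)[C@H](O)CO | starting material
2 | (2S,4R,5R)-4-(hydroxymethyl)-2-phenyl-1,3-dioxan-5-ol | OC[C@H]1O[C@@H](c2ccccc2)OC[C@H]1O | intermediate
3 | (2S,4R,5R)-4-{[(tert-butyldimethylsilyl)oxy]methyl}-2-phenyl-1,3-dioxan-5-ol | CC(C)(C)[Si](C)(C)OC[C@H]1O[C@@H](c2ccccc2)OC[C@H]1O | intermediate
4 | (2S,4R)-4-{[(tert-butyldimethylsilyl)oxy]methyl}-2-phenyl-1,3-dioxan-5-one | CC(C)(C)[Si](C)(C)OC[C@H]1O[C@@H](c2ccccc2)OCC1=O | intermediate
5 | acryloyl chloride (prop-2-enoyl chloride) | C=CC(=O)Cl | starting material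
6 | 1-[(2S,4S)-4-{[(tert-butyldimethylsilyl)oxy]methyl}-2-phenyl-4H-1,3-dioxin-5-yl]pyrrolidine (enamine, not isolated; the C4 centre is labile and is erased in the same flask) | CC(C)(C)[Si](C)(C)OC[C@H]1O[C@@H](c2ccccc2)OC=C1N1CCCC1 | intermediate
7 | pyrrolidinium (iminium) chloride of 8 at the bridge carbon (not isolated) | [Cl-].CC(C)(C)[Si](C)(C)OC[C@]12O[C@@H](c3ccccc3)O[C@H](CCC1=O)C2=[N+]1CCCC1 | intermediate
8 | (1R,3S,5S)-5-{[(tert-butyldimethylsilyl)oxy]methyl}-3-phenyl-2,4-dioxabicyclo[3.3.1]nonane-6,9-dione (phenyl exo) | CC(C)(C)[Si](C)(C)OC[C@]12O[C@@H](c3ccccc3)O[C@H](CCC1=O)C2=O | intermediate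
9 | (1R,3S,5S)-5-{[(tert-butyldimethylsilyl)oxy]methyl}-3-phenyl-6-[(trimethylsilyl)oxy]-2,4-dioxabicyclo[3.3.1]non-6-en-9-one (not isolated) | CC(C)(C)[Si](C)(C)OC[C@]12O[C@@H](c3ccccc3)O[C@H](CC=C1O[Si](C)(C)C)C2=O | intermediate
10 | (1R,3S,5S)-5-{[(tert-butyldimethylsilyl)oxy]methyl}-3-phenyl-2,4-dioxabicyclo[3.3.1]non-7-ene-6,9-dione | CC(C)(C)[Si](C)(C)OC[C@]12O[C@@H](c3ccccc3)O[C@H](C=CC1=O)C2=O | intermediate
11 | (1R,3S,5R,9S)-5-{[(tert-butyldimethylsilyl)oxy]methyl}-9-hydroxy-3-phenyl-2,4-dioxabicyclo[3.3.1]non-7-en-6-one | CC(C)(C)[Si](C)(C)OC[C@]12O[C@@H](c3ccccc3)O[C@H](C=CC1=O)[C@@H]2O | intermediate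
12 | (1R,3S,5R,9S)-9-hydroxy-5-(hydroxymethyl)-3-phenyl-2,4-dioxabicyclo[3.3.1]non-7-en-6-one | OC[C@]12O[C@@H](c3ccccc3)O[C@H](C=CC1=O)[C@@H]2O | intermediate
13 | [(1R,3S,5R,9S)-9-(benzoyloxy)-6-oxo-3-phenyl-2,4-dioxabicyclo[3.3.1]non-7-en-5-yl]methyl benzoate | O=C(OC[C@]12O[C@@H](c3ccccc3)O[C@H](C=CC1=O)[C@@H]2OC(=O)c1ccccc1)c1ccccc1 | intermediate
14 | [(1R,5R,6S)-6-(benzoyloxy)-1,5-dihydroxy-2-oxocyclohex-3-en-1-yl]methyl benzoate | O=C(OC[C@]1(O)C(=O)C=C[C@@H](O)[C@@H]1OC(=O)c1ccccc1)c1ccccc1 | target

Total step count: 9
Longest linear sequence: 9 steps (1 to 14)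

Steps most likely to fail

Step 4. Several processes could prevent both bonds from forming in one flask:
- The enamine carbon may be acylated directly.
- An acetal oxygen may be lost by beta-elimination from the iminium/enamine manifold at reflux.
- The acetal carbon may epimerise under the influence of the amine hydrochloride, which would erode enantiopurity.
- The second closure at the hindered C1 may stall.

The fallback sets out from 4 and returns at 8, and builds the two bonds stepwise at a lower oxidation level. The enamine of 4 is added at low temperature to acrolein (Stork conjugate addition). Mild aqueous hydrolysis then gives the keto aldehyde F1. Catalytic DBU in CH2Cl2 promotes an intramolecular aldol addition. Only the C1 enolate can reach the aldehyde through a six-membered ring, and the epimerisable C5 adjusts to the axial chain, which gives the bicyclic ketol F2 (carbinol configuration inconsequential). Dess–Martin oxidation of F2 delivers 8.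

Step 6. Facial selectivity may be poor or reversed (hydride arriving from the enone side), and partial reduction of the enone carbonyl may compete. The fallback sets out from 10 and returns at 13, and turns the wrong face into an asset:
- The reduction is run so that the epimeric alcohol F3 is collected.
- A Mitsunobu reaction (PPh3, DIAD, benzoic acid, THF) displaces the activated oxygen with inversion. Benzoate enters from the same enone-side face that hydride preferred, and the C6 benzoate F4 results.
- HF·pyridine frees the primary alcohol F5.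
- BzCl/pyridine/DMAP gives 13.

Step 5. The silyl triflate may activate the benzylidene acetal or the very electrophilic bridge ketone, or the palladium enolate may be protonated back to the saturated ketone instead of eliminating. The fallback sets out from 8 and returns at 10, and uses selenoxide syn-elimination instead of palladium chemistry. LiHMDS then PhSeCl in THF at −78 °C gives the alpha-phenylselanyl ketone F6; either C3 epimer serves, since C4 carries two hydrogens. H2O2/pyridine in CH2Cl2 at 0 °C oxidises F6, and elimination gives 10.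

Further compounds
F1 | step 4 | 3-[(2S,4R,6R)-6-{[(tert-butyldimethylsilyl)oxy]methyl}-5-oxo-2-phenyl-1,3-dioxan-4-yl]propanal (chain drawn axial, centre epimerisable) | CC(C)(C)[Si](C)(C)OC[C@H]1O[C@@H](c2ccccc2)O[C@H](CCC=O)C1=O
F2 | step 4 | 5-{[(tert-butyldimethylsilyl)oxy]methyl}-6-hydroxy-3-phenyl-2,4-dioxabicyclo[3.3.1]nonan-9-one (ring stereocentres as in 8, C6 carbinol of the bicycle undefined) | CC(C)(C)[Si](C)(C)OC[C@]12O[C@@H](c3ccccc3)O[C@H](CCC1O)C2=O
F3 | step 6 | (1R,3S,5R,9R)-5-{[(tert-butyldimethylsilyl)oxy]methyl}-9-hydroxy-3-phenyl-2,4-dioxabicyclo[3.3.1]non-7-en-6-one (9-epimer of 11) | CC(C)(C)[Si](C)(C)OC[C@]12O[C@@H](c3ccccc3)O[C@H](C=CC1=O)[C@H]2O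
F4 | step 6 | (1R,3S,5R,9S)-5-{[(tert-butyldimethylsilyl)oxy]methyl}-6-oxo-3-phenyl-2,4-dioxabicyclo[3.3.1]non-7-en-9-yl benzoate | CC(C)(C)[Si](C)(C)OC[C@]12O[C@@H](c3ccccc3)O[C@H](C=CC1=O)[C@@H]2OC(=O)c1ccccc1
F5 | step 6 | (1R,3S,5R,9S)-5-(hydroxymethyl)-6-oxo-3-phenyl-2,4-dioxabicyclo[3.3.1]non-7-en-9-yl benzoate | OC[C@]12O[C@@H](c3ccccc3)O[C@H](C=CC1=O)[C@@H]2OC(=O)c1ccccc1
F6 | step 5 | 5-{[(tert-butyldimethylsilyl)oxy]methyl}-3-phenyl-7-(phenylselanyl)-2,4-dioxabicyclo[3.3.1]nonane-6,9-dione (ring stereocentres as in 8, selenide carbon undefined) | CC(C)(C)[Si](C)(C)OC[C@]12O[C@@H](c3ccccc3)O[C@H](CC([Se]c3ccccc3)C1=O)C2=O
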